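**Retrosynthetic overview**
1. Target 18 is a (3R)-isoflavanone: ring A (C-methylphloroglucinol ring), ring B (5′-geranylresorcinol ring) and the pyranone ring C (O1, C2, C3, C4).
2. Key disconnection C2–C3 of ring C: C2 is a methylene bound only to the ring oxygen O1 (a methyl aryl ether of ring A in disguise) and C3 lies between the C4 carbonyl and ring B (a donor/acceptor carbene site), so an enantioselective intramolecular carbene C–H insertion into an O–CH3 group closes ring C and sets C3 at once.
3. The α-aryl-α-diazoketone comes from a deoxybenzoin (Regitz diazo transfer), itself made by Pd-catalysed α-arylation joining a ring A methyl ketone to a ring B aryl bromide.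
4. Ring A: 5-methoxyresorcinol, two directed ortho-metalations (C-methyl, then acetyl). Ring B: 4,6-dibromoresorcinol, mono-exchange and geranylation. All other phenols are silyl ethers (no C–H next to oxygen), removed last with bifluoride.
5. Ring order: rings A and B are bought as arenes; ring C is the only ring formed, in step 10.

Key step: step 10

Assumption: the sense of induction of the chiral catalyst in step 10 cannot be predicted safely for this substrate; the route is written with Rh2(S-PTAD)4, dirhodium tetrakis[(S)-(1-adamantyl)(N-phthalimido)acetate], and the mirror-image catalyst Rh2(R-PTAD)4 takes its place unchanged should a pilot run show the (3S) series.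

Step 1
Reactants: 1 5-methoxybenzene-1,3-diol (5-methoxyresorcinol)
Product: 2 1-methoxy-3,5-bis(methoxymethoxy)benzene
Conditions: NaH, MOMCl, DMF, 0 °C to rt
Reagents that add atoms: chloromethyl methyl ether, COCCl
Why: Williamson-type O-alkylation of both phenoxides (MOM protection) should install the two acetal groups that later direct both ortho-lithiations, while the native methyl ether stays as the future C2.

Step 2
Reactants: 2 1-methoxy-3,5-bis(methoxymethoxy)benzene
Product: 4 5-methoxy-1,3-bis(methoxymethoxy)-2-methylbenzene, via aryllithium 3 (not isolated)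
Conditions: n-BuLi, THF, 0 °C; then MeI, −78 °C to rt
Reagents that add atoms: iodomethane, CI
Why: Directed ortho-metalation should occur at the ring position flanked by the two methoxymethoxy groups, the strongest pair of lithium-coordinating directors, and the aryllithium is then methylated by SN2 attack on iodomethane.

Step 3
Reactants: 4 5-methoxy-1,3-bis(methoxymethoxy)-2-methylbenzene
Product: 7 1-[6-methoxy-2,4-bis(methoxymethoxy)-3-methylphenyl]ethan-1-one, via aryllithium 5 (not isolated), via lithium hemiaminal alkoxide 6 (not isolated)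
Conditions: n-BuLi, TMEDA, THF, 0 °C; then N-methoxy-N-methylacetamide, −78 to 0 °C; then H2O
Reagents that add atoms: N-methoxy-N-methylacetamide, CC(=O)N(C)OC
Why: A second directed ortho-metalation at one of the two equivalent remaining ring positions (between OMe and OMOM) followed by Weinreb ketone synthesis should give the methyl ketone, the chelated tetrahedral intermediate preventing over-addition.

Step 4
Reactants: 7 1-[6-methoxy-2,4-bis(methoxymethoxy)-3-methylphenyl]ethan-1-one
Product: 8 1-(2,4-dihydroxy-6-methoxy-3-methylphenyl)ethan-1-one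
Conditions: 3 M HCl (aq.), MeOH, 50 °C
Reagents that add atoms: none
Why: Acid-catalysed acetal exchange with methanol (MOM cleavage) should free both phenols while the aryl methyl ether and the ketone are inert, and it is placed before the acid-sensitive geranyl group enters.

Step 5
Reactants: 8 1-(2,4-dihydroxy-6-methoxy-3-methylphenyl)ethan-1-one
Product: 9 1-[2,4-bis(tert-butyldimethylsilyloxy)-6-methoxy-3-methylphenyl]ethan-1-one
Conditions: TBSCl, imidazole, DMAP (cat.), DMF, 50 °C
Reagents that add atoms: tert-butyldimethylsilyl chloride, CC(C)(C)[Si](C)(C)Cl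
Why: Imidazole-promoted silylation of both phenols (the chelated, hindered one needs DMAP and warming) should give silyl ethers, which carry no C–H bond next to oxygen and so cannot compete in the carbene step.

Step 6
Reactants: 10 4,6-dibromobenzene-1,3-diol (4,6-dibromoresorcinol)
Product: 11 1,5-dibromo-2,4-bis(tert-butyldimethylsilyloxy)benzene
Conditions: TBSCl, imidazole, DMF, rt
Reagents that add atoms: tert-butyldimethylsilyl chloride, CC(C)(C)[Si](C)(C)Cl
Why: Standard imidazole-promoted silylation of the two unhindered phenols should give the C2v-symmetric dibromide in which both bromines are equivalent.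

Step 7
Reactants: 11 1,5-dibromo-2,4-bis(tert-butyldimethylsilyloxy)benzene; 12 geranyl bromide, (2E)-1-bromo-3,7-dimethylocta-2,6-diene
Product: 14 1-bromo-2,4-bis(tert-butyldimethylsilyloxy)-5-[(2E)-3,7-dimethylocta-2,6-dien-1-yl]benzene, via arylmagnesium chloride 13 (not isolated)
Conditions: i-PrMgCl·LiCl, THF, 0 °C to rt; then CuBr·SMe2 (10 mol%), 12, −20 to 0 °C
Reagents that add atoms: none
Why: Bromine–magnesium exchange should stop after one of the two equivalent C–Br bonds (the arylmagnesium deactivates the second), and copper-catalysed SN2 allylation at the primary carbon of geranyl bromide keeps the E geometry; magnesium rather than lithium avoids retro-Brook silyl migration.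

Step 8
Reactants: 9 1-[2,4-bis(tert-butyldimethylsilyloxy)-6-methoxy-3-methylphenyl]ethan-1-one; 14 1-bromo-2,4-bis(tert-butyldimethylsilyloxy)-5-[(2E)-3,7-dimethylocta-2,6-dien-1-yl]benzene
Product: 15 1-[2,4-bis(tert-butyldimethylsilyloxy)-6-methoxy-3-methylphenyl]-2-{2,4-bis(tert-butyldimethylsilyloxy)-5-[(2E)-3,7-dimethylocta-2,6-dien-1-yl]phenyl}ethan-1-one
Conditions: Pd(OAc)2 (5 mol%), XPhos (10 mol%), K3PO4, toluene, 90 °C
Reagents that add atoms: none
Why: Palladium-catalysed ketone α-arylation (Buchwald–Hartwig type) of the methyl ketone enolate with the aryl bromide should give the deoxybenzoin, with the bulky biaryl phosphine enabling oxidative addition into the electron-rich bromide, the ortho substituents on both partners blocking a second arylation and anhydrous K3PO4 sparing the silyl ethers.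

Step 9
Reactants: 15 the deoxybenzoin of step 8
Product: 16 1-[2,4-bis(tert-butyldimethylsilyloxy)-6-methoxy-3-methylphenyl]-2-{2,4-bis(tert-butyldimethylsilyloxy)-5-[(2E)-3,7-dimethylocta-2,6-dien-1-yl]phenyl}-2-diazoethan-1-one
Conditions: p-ABSA, DBU, MeCN/CH2Cl2 (dry), 0 °C to rt
Reagents that add atoms: 4-acetamidobenzenesulfonyl azide, CC(=O)Nc1ccc(cc1)S(=O)(=O)N=[N+]=[N-]
Why: Regitz diazo transfer should work directly because the methylene is both benzylic and α to the ketone, so DBU generates the enolate, which attacks the terminal nitrogen of the sulfonyl azide and expels the sulfonamide.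

Step 10
Reactants: 16 the α-aryl-α-diazoketone of step 9
Product: 17 (3R)-5,7-bis(tert-butyldimethylsilyloxy)-3-{2,4-bis(tert-butyldimethylsilyloxy)-5-[(2E)-3,7-dimethylocta-2,6-dien-1-yl]phenyl}-6-methyl-2,3-dihydro-4H-chromen-4-one
Conditions: Rh2(S-PTAD)4 (1 mol%), 2,2-dimethylbutane, 25 to 50 °C, slow addition of 16 at high dilution
Reagents that add atoms: none
Why: Proposed new method: the dirhodium tetracarboxylate should expel N2 from 16 to give a rhodium-bound donor/acceptor carbene at C3 (donor ring B, acceptor the C4 aryl ketone), which inserts through a concerted, hydride-transfer-like three-centre transition state into a C–H bond of the ortho methoxy group of ring A, so that the methoxy carbon becomes C2 and the C2–C3 and C3–H bonds form together. The closest known reaction types are the enantioselective dirhodium-catalysed intramolecular C–H insertion of 2-alkoxyaryl diazoketones to chroman-4-ones and of aryldiazoacetates into ether C–H bonds to give dihydrobenzofurans, together with the intermolecular insertion of donor/acceptor carbenes into the methyl C–H bonds of methyl ethers; new is the pairing of an α-aryl-α-diazoketone with a primary O–CH3 bond to create a tertiary α-aryl ketone stereocentre. Ring C closes as a six-membered ring by 1,6-C–H insertion through a six-membered cyclic transition state. C3, the only stereocentre, is set by the chiral carboxylate pocket of the catalyst, which shields one face of the carbene so that carbon and hydrogen are delivered to the other, and it forms under neutral conditions that cannot epimerise it. The step needs site selectivity for the O–CH3 hydrogens over all other C–H bonds and over ylide pathways: the methoxy group is the only oxygen substituent with α-hydrogens (every other oxygen is a silyl ether with unactivated Si–CH3 bonds), the geranyl chain sits meta on ring B and cannot reach the carbene intramolecularly, and the five-membered oxonium ylide from the methoxy oxygen has no good migrating group and should revert. Slow addition at high dilution suppresses carbene dimerisation and intermolecular attack on the geranyl alkenes.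

Step 11
Reactants: 17 the tetrasilylated (3R)-isoflavanone of step 10
Product: 18 (3R)-3-{5-[(2E)-3,7-dimethylocta-2,6-dien-1-yl]-2,4-dihydroxyphenyl}-5,7-dihydroxy-6-methyl-2,3-dihydro-4H-chromen-4-one
Conditions: KHF2, MeOH/THF, rt
Reagents that add atoms: none
Why: Bifluoride-mediated Si–O cleavage of the four aryl silyl ethers (fluoride desilylation) should proceed under weakly acidic, base-free conditions, which avoids enolisation or retro-oxa-Michael opening at C3 and is too mild to cyclise the geranyl group onto the neighbouring phenol.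

**Compound list**
1 | 5-methoxybenzene-1,3-diol | COc1cc(O)cc(O)c1 | starting material
2 | 1-methoxy-3,5-bis(methoxymethoxy)benzene | COCOc1cc(OC)cc(OCOC)c1 | intermediate
3 | [4-methoxy-2,6-bis(methoxymethoxy)phenyl]lithium | [Li]c1c(OCOC)cc(OC)cc1OCOC | intermediate
4 | 5-methoxy-1,3-bis(methoxymethoxy)-2-methylbenzene | Cc1c(OCOC)cc(OC)cc1OCOC | intermediate
5 | [6-methoxy-2,4-bis(methoxymethoxy)-3-methylphenyl]lithium | [Li]c1c(OC)cc(OCOC)c(C)c1OCOC | intermediate
6 | lithium 1-[methoxy(methyl)amino]-1-[6-methoxy-2,4-bis(methoxymethoxy)-3-methylphenyl]ethan-1-olate | CC(O[Li])(N(C)OC)c1c(OC)cc(OCOC)c(C)c1OCOC | intermediate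
7 | 1-[6-methoxy-2,4-bis(methoxymethoxy)-3-methylphenyl]ethan-1-one | CC(=O)c1c(OC)cc(OCOC)c(C)c1OCOC | intermediate
8 | 1-(2,4-dihydroxy-6-methoxy-3-methylphenyl)ethan-1-one | CC(=O)c1c(OC)cc(O)c(C)c1O | intermediate
9 | 1-[2,4-bis(tert-butyldimethylsilyloxy)-6-methoxy-3-methylphenyl]ethan-1-one | CC(=O)c1c(OC)cc(O[Si](C)(C)C(C)(C)C)c(C)c1O[Si](C)(C)C(C)(C)C | intermediate
10 | 4,6-dibromobenzene-1,3-diol | Oc1cc(O)c(Br)cc1Br | starting material
11 | 1,5-dibromo-2,4-bis(tert-butyldimethylsilyloxy)benzene | CC(C)(C)[Si](C)(C)Oc1cc(O[Si](C)(C)C(C)(C)C)c(Br)cc1Br | intermediate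
12 | geranyl bromide, (2E)-1-bromo-3,7-dimethylocta-2,6-diene | CC(C)=CCC/C(C)=C/CBr | starting material
13 | [5-bromo-2,4-bis(tert-butyldimethylsilyloxy)phenyl]magnesium chloride | Cl[Mg]c1cc(Br)c(O[Si](C)(C)C(C)(C)C)cc1O[Si](C)(C)C(C)(C)C | intermediate
14 | 1-bromo-2,4-bis(tert-butyldimethylsilyloxy)-5-[(2E)-3,7-dimethylocta-2,6-dien-1-yl]benzene | CC(C)=CCC/C(C)=C/Cc1cc(Br)c(O[Si](C)(C)C(C)(C)C)cc1O[Si](C)(C)C(C)(C)C | intermediate
15 | 1-[2,4-bis(tert-butyldimethylsilyloxy)-6-methoxy-3-methylphenyl]-2-{2,4-bis(tert-butyldimethylsilyloxy)-5-[(2E)-3,7-dimethylocta-2,6-dien-1-yl]phenyl}ethan-1-one | CC(C)=CCC/C(C)=C/Cc1cc(CC(=O)c2c(OC)cc(O[Si](C)(C)C(C)(C)C)c(C)c2O[Si](C)(C)C(C)(C)C)c(O[Si](C)(C)C(C)(C)C)cc1O[Si](C)(C)C(C)(C)C | intermediate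
16 | 1-[2,4-bis(tert-butyldimethylsilyloxy)-6-methoxy-3-methylphenyl]-2-{2,4-bis(tert-butyldimethylsilyloxy)-5-[(2E)-3,7-dimethylocta-2,6-dien-1-yl]phenyl}-2-diazoethan-1-one | CC(C)=CCC/C(C)=C/Cc1cc(C(=[N+]=[N-])C(=O)c2c(OC)cc(O[Si](C)(C)C(C)(C)C)c(C)c2O[Si](C)(C)C(C)(C)C)c(O[Si](C)(C)C(C)(C)C)cc1O[Si](C)(C)C(C)(C)C | intermediate
17 | (3R)-5,7-bis(tert-butyldimethylsilyloxy)-3-{2,4-bis(tert-butyldimethylsilyloxy)-5-[(2E)-3,7-dimethylocta-2,6-dien-1-yl]phenyl}-6-methyl-2,3-dihydro-4H-chromen-4-one | CC(C)=CCC/C(C)=C/Cc1cc([C@@H]2COc3cc(O[Si](C)(C)C(C)(C)C)c(C)c(O[Si](C)(C)C(C)(C)C)c3C2=O)c(O[Si](C)(C)C(C)(C)C)cc1O[Si](C)(C)C(C)(C)C | intermediate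
18 | (3R)-3-{5-[(2E)-3,7-dimethylocta-2,6-dien-1-yl]-2,4-dihydroxyphenyl}-5,7-dihydroxy-6-methyl-2,3-dihydro-4H-chromen-4-one | CC(C)=CCC/C(C)=C/Cc1cc([C@@H]2COc3cc(O)c(C)c(O)c3C2=O)c(O)cc1O | target

**Step count and risks**
Total steps: 11. Longest linear sequence: 9 steps (steps 1–5 and 8–11); steps 6–7 form the ring B branch.

Steps most likely to fail:

1. Step 10 (proposed new method). The carbene may be diverted into oxonium-ylide pathways (attack of the methoxy or a silyloxy oxygen followed by methyl or silyl shift to benzofuranone-type products), may undergo Wolff rearrangement, or the catalyst may discriminate the carbene faces poorly. The fallback uses known chemistry only; it sets out from 9 and 14 and comes back at 17. Chelation-controlled cleavage of the methyl ether next to the acetyl group of 9 with BCl3 (CH2Cl2, −78 °C) should give the phenol 1-[2,4-bis(tert-butyldimethylsilyloxy)-6-hydroxy-3-methylphenyl]ethan-1-one F1. Condensation with N,N-dimethylformamide dimethyl acetal (toluene, 90 °C) should give the enaminone (2E)-1-[2,4-bis(tert-butyldimethylsilyloxy)-6-hydroxy-3-methylphenyl]-3-(dimethylamino)prop-2-en-1-one F2, and iodine (pyridine, CHCl3, rt) should close it to 5,7-bis(tert-butyldimethylsilyloxy)-3-iodo-6-methyl-4H-chromen-4-one F3. In parallel, Miyaura borylation of 14 (bis(pinacolato)diboron, Pd(dppf)Cl2, KOAc, dioxane, 80 °C) should give the ring B pinacol boronate F4. Suzuki–Miyaura coupling of the two (Pd(PPh3)4, anhydrous K3PO4, toluene/dioxane, 80 °C) should give the tetrasilylated isoflavone F5. Asymmetric transfer hydrogenation (RuCl(p-cymene)[(R,R)-TsDPEN] or its antipode, HCO2H/Et3N, EtOAc, 40 °C) reduces the C2–C3 double bond and then, by dynamic kinetic resolution of the rapidly racemising isoflavanone, the ketone, and should give the cis-(3R,4R)-isoflavan-4-ol F6. Dess–Martin periodinane (NaHCO3, CH2Cl2, 0 °C) should then return ketone 17 with C3 untouched.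

2. Step 8. Oxidative addition into the electron-rich, ortho-silyloxy aryl bromide and coupling with the hindered enolate may stall, with protodebromination or silyl loss under the hot basic conditions taking over. The fallback sets out from 9 and 14 and comes back at 16, moving diazo transfer ahead of the aryl–carbon bond formation. Trifluoroacetylation of the lithium enolate of 9 (LiHMDS, 2,2,2-trifluoroethyl trifluoroacetate, THF, −78 °C) should give the diketone 1-[2,4-bis(tert-butyldimethylsilyloxy)-6-methoxy-3-methylphenyl]-4,4,4-trifluorobutane-1,3-dione F7 (not isolated). Detrifluoroacetylative diazo transfer (methanesulfonyl azide, Et3N, H2O, MeCN) should give the diazomethyl ketone 1-[2,4-bis(tert-butyldimethylsilyloxy)-6-methoxy-3-methylphenyl]-2-diazoethan-1-one F8. Bromide 14 is converted by copper-catalysed aromatic Finkelstein exchange (CuI, NaI, trans-N,N′-dimethylcyclohexane-1,2-diamine, dioxane, 110 °C) into the aryl iodide 2,4-bis(tert-butyldimethylsilyloxy)-5-[(2E)-3,7-dimethylocta-2,6-dien-1-yl]-1-iodobenzene F9. Palladium-catalysed C–H arylation of the acyldiazomethane with retention of the diazo group (Pd(PPh3)4, Ag2CO3, Et3N, toluene, rt) should then give 16 directly.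

3. Step 9. Diazo transfer to the crowded enolate may be slow, so that the amidine base strips aryl silyl ethers or the electron-rich diazo compound decomposes during the long basic reaction. The fallback sets out from 15 and comes back at 16, introducing the diazo nitrogen by hydrazone chemistry instead. Enolate hydroxylation (KHMDS, THF, −78 °C; 2-(phenylsulfonyl)-3-phenyloxaziridine) should give the racemic α-hydroxy ketone 1-[2,4-bis(tert-butyldimethylsilyloxy)-6-methoxy-3-methylphenyl]-2-{2,4-bis(tert-butyldimethylsilyloxy)-5-[(2E)-3,7-dimethylocta-2,6-dien-1-yl]phenyl}-2-hydroxyethan-1-one F10. Dess–Martin oxidation should give the corresponding 1,2-diketone (ethane-1,2-dione) F11. Condensation with p-toluenesulfonyl hydrazide (THF, rt) should occur at the ring B side carbonyl, the other being shielded by the 2,6-disubstituted ring A, to give the mono-tosylhydrazone F12. Bamford–Stevens elimination of sulfinate (Et3N, CH2Cl2, rt) should then give 16.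

**Further compounds**
F1 | step 10 | 1-[2,4-bis(tert-butyldimethylsilyloxy)-6-hydroxy-3-methylphenyl]ethan-1-one | CC(=O)c1c(O)cc(O[Si](C)(C)C(C)(C)C)c(C)c1O[Si](C)(C)C(C)(C)C
F2 | step 10 | (2E)-1-[2,4-bis(tert-butyldimethylsilyloxy)-6-hydroxy-3-methylphenyl]-3-(dimethylamino)prop-2-en-1-one | CN(C)/C=C/C(=O)c1c(O)cc(O[Si](C)(C)C(C)(C)C)c(C)c1O[Si](C)(C)C(C)(C)C
F3 | step 10 | 5,7-bis(tert-butyldimethylsilyloxy)-3-iodo-6-methyl-4H-chromen-4-one | Cc1c(O[Si](C)(C)C(C)(C)C)cc2occ(I)c(=O)c2c1O[Si](C)(C)C(C)(C)C
F4 | step 10 | 2-{2,4-bis(tert-butyldimethylsilyloxy)-5-[(2E)-3,7-dimethylocta-2,6-dien-1-yl]phenyl}-4,4,5,5-tetramethyl-1,3,2-dioxaborolane | CC(C)=CCC/C(C)=C/Cc1cc(B2OC(C)(C)C(C)(C)O2)c(O[Si](C)(C)C(C)(C)C)cc1O[Si](C)(C)C(C)(C)C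
F5 | step 10 | 5,7-bis(tert-butyldimethylsilyloxy)-3-{2,4-bis(tert-butyldimethylsilyloxy)-5-[(2E)-3,7-dimethylocta-2,6-dien-1-yl]phenyl}-6-methyl-4H-chromen-4-one | CC(C)=CCC/C(C)=C/Cc1cc(-c2coc3cc(O[Si](C)(C)C(C)(C)C)c(C)c(O[Si](C)(C)C(C)(C)C)c3c2=O)c(O[Si](C)(C)C(C)(C)C)cc1O[Si](C)(C)C(C)(C)C
F6 | step 10 | (3R,4R)-5,7-bis(tert-butyldimethylsilyloxy)-3-{2,4-bis(tert-butyldimethylsilyloxy)-5-[(2E)-3,7-dimethylocta-2,6-dien-1-yl]phenyl}-6-methyl-3,4-dihydro-2H-chromen-4-ol (cis) | CC(C)=CCC/C(C)=C/Cc1cc([C@@H]2COc3cc(O[Si](C)(C)C(C)(C)C)c(C)c(O[Si](C)(C)C(C)(C)C)c3[C@@H]2O)c(O[Si](C)(C)C(C)(C)C)cc1O[Si](C)(C)C(C)(C)C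
F7 | step 8 | 1-[2,4-bis(tert-butyldimethylsilyloxy)-6-methoxy-3-methylphenyl]-4,4,4-trifluorobutane-1,3-dione | O=C(CC(=O)C(F)(F)F)c1c(OC)cc(O[Si](C)(C)C(C)(C)C)c(C)c1O[Si](C)(C)C(C)(C)C
F8 | step 8 | 1-[2,4-bis(tert-butyldimethylsilyloxy)-6-methoxy-3-methylphenyl]-2-diazoethan-1-one | [N-]=[N+]=CC(=O)c1c(OC)cc(O[Si](C)(C)C(C)(C)C)c(C)c1O[Si](C)(C)C(C)(C)C
F9 | step 8 | 2,4-bis(tert-butyldimethylsilyloxy)-5-[(2E)-3,7-dimethylocta-2,6-dien-1-yl]-1-iodobenzene | CC(C)=CCC/C(C)=C/Cc1cc(I)c(O[Si](C)(C)C(C)(C)C)cc1O[Si](C)(C)C(C)(C)C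
F10 | step 9 | 1-[2,4-bis(tert-butyldimethylsilyloxy)-6-methoxy-3-methylphenyl]-2-{2,4-bis(tert-butyldimethylsilyloxy)-5-[(2E)-3,7-dimethylocta-2,6-dien-1-yl]phenyl}-2-hydroxyethan-1-one (racemic) | CC(C)=CCC/C(C)=C/Cc1cc(C(O)C(=O)c2c(OC)cc(O[Si](C)(C)C(C)(C)C)c(C)c2O[Si](C)(C)C(C)(C)C)c(O[Si](C)(C)C(C)(C)C)cc1O[Si](C)(C)C(C)(C)C
F11 | step 9 | 1-[2,4-bis(tert-butyldimethylsilyloxy)-6-methoxy-3-methylphenyl]-2-{2,4-bis(tert-butyldimethylsilyloxy)-5-[(2E)-3,7-dimethylocta-2,6-dien-1-yl]phenyl}ethane-1,2-dione | CC(C)=CCC/C(C)=C/Cc1cc(C(=O)C(=O)c2c(OC)cc(O[Si](C)(C)C(C)(C)C)c(C)c2O[Si](C)(C)C(C)(C)C)c(O[Si](C)(C)C(C)(C)C)cc1O[Si](C)(C)C(C)(C)C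
F12 | step 9 | N′-(1-{2,4-bis(tert-butyldimethylsilyloxy)-5-[(2E)-3,7-dimethylocta-2,6-dien-1-yl]phenyl}-2-[2,4-bis(tert-butyldimethylsilyloxy)-6-methoxy-3-methylphenyl]-2-oxoethylidene)-4-methylbenzenesulfonohydrazide | CC(C)=CCC/C(C)=C/Cc1cc(C(=NNS(=O)(=O)c3ccc(C)cc3)C(=O)c2c(OC)cc(O[Si](C)(C)C(C)(C)C)c(C)c2O[Si](C)(C)C(C)(C)C)c(O[Si](C)(C)C(C)(C)C)cc1O[Si](C)(C)C(C)(C)C
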